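**Retrosynthetic overview**

1. The C15 acetate and the C12–C13 bond are made last: acetylation, then B-alkyl Suzuki–Miyaura coupling of a C9 vinyl group with an (E)-enol triflate that already carries the 13E geometry.
2. Ring A is opened at C1=C10 and is formed last, by intramolecular McMurry coupling of a C1 aldehyde with the C10 ketone of ring B.
3. Enabling feature: the only ring unsaturation is the C1=C10 olefin of ring A at the A/B fusion. C10 is a ring B carbon flanked by quaternary C9 and methine C5, and is 1,6-related to C1 through C2–C3–C4–C5, so both olefin carbons can be carbonyl carbons and the alkene can form nowhere else.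
4. The ring B stereocentres are relayed from C5 on a 2-methylcyclohexenone (C10=O): cuprate methyl to C8 cis to the C5 substituent, then C9 enolate aldol (later the vinyl group) anti to it.
5. C4/C5 come from a temporary cis-fused γ-lactone ring (C18–O–C10, by iodolactonization) that is methylated on its convex face; C5 itself comes from an enantioconvergent Tsuji–Trost alkylation. Ring order: ring B (bought carbocycle), temporary lactone, ring A.

Key step: step 14

Remark: carbons are numbered as in the halimane skeleton (C4 = ester-bearing quaternary carbon, C5/C10 = ring-fusion carbons, C8/C9 = methyl-bearing ring B carbons, C18 = ester carbon). The ligand antipode in step 3 is assumed to be the one that delivers the (1S) adduct, as the usual model predicts for the (1R,2R) ligand; otherwise its enantiomer is used.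

**Step 1**
Reactants: 1 dimethyl malonate; 2 2-(2-bromoethyl)-1,3-dioxolane
Product: 3 dimethyl 2-[2-(1,3-dioxolan-2-yl)ethyl]propanedioate
Conditions: NaH, 1 in excess, THF/DMF, 0 → 60 °C
Reagents that add atoms: none
Why: Malonic ester alkylation (SN2) of the sodium enolate of 1, kept in excess to suppress dialkylation, by the primary bromide 2; no stereocentre is formed.

**Step 2**
Reactants: 4 cyclohex-2-en-1-ol (racemic)
Product: 5 cyclohex-2-en-1-yl methyl carbonate (racemic)
Conditions: ClCO2Me, pyridine, CH2Cl2, 0 °C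
Reagents that add atoms: methyl chloroformate, COC(=O)Cl
Why: O-Acylation of the allylic alcohol installs the carbonate leaving group for palladium ionization; the racemate is acceptable because step 3 is enantioconvergent.

**Step 3**
Reactants: 5 cyclohex-2-en-1-yl methyl carbonate; 3 dimethyl 2-[2-(1,3-dioxolan-2-yl)ethyl]propanedioate
Product: 6 dimethyl 2-[(1S)-cyclohex-2-en-1-yl]-2-[2-(1,3-dioxolan-2-yl)ethyl]propanedioate
Conditions: Pd2(dba)3·CHCl3 (2.5 mol %), (1R,2R)-DACH-phenyl bis(2-diphenylphosphanylbenzamide) ligand (7.5 mol %), CH2Cl2, rt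
Reagents that add atoms: none
Why: Tsuji–Trost asymmetric allylic alkylation, in which both enantiomers of 5 ionize to the same meso π-allylpalladium complex, the methoxide released with CO2 deprotonates 3, and the chiral ligand steers the malonate onto one enantiotopic allyl terminus, which should set C5 as (S).

**Step 4**
Reactants: 6 dimethyl 2-[(1S)-cyclohex-2-en-1-yl]-2-[2-(1,3-dioxolan-2-yl)ethyl]propanedioate
Product: 8 2-[(1S)-cyclohex-2-en-1-yl]-4-(1,3-dioxolan-2-yl)butanoic acid (both C2 epimers), via monomethyl ester 7 (not isolated)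
Conditions: LiCl, H2O, DMSO, 155 °C; then LiOH, H2O, 60 °C; 1 M HCl to pH 4, 0 °C
Reagents that add atoms: lithium hydroxide, [Li+].[OH-]
Why: Krapcho dealkoxycarbonylation removes one ester under neutral conditions that spare the dioxolane and saponification of the remaining ester gives the acid, the C4 epimer mixture being irrelevant because C4 is re-enolized in step 6.

**Step 5**
Reactants: 8 2-[(1S)-cyclohex-2-en-1-yl]-4-(1,3-dioxolan-2-yl)butanoic acid
Product: 10 (3aR,7aR)-3-[2-(1,3-dioxolan-2-yl)ethyl]-3a,4,5,7a-tetrahydro-1-benzofuran-2(3H)-one (both C3 epimers), via iodolactone 9 (not isolated)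
Conditions: I2, NaHCO3, THF/H2O, 0 °C, dark; Na2S2O3 wash and solvent switch; DBU, PhMe, 80 °C
Reagents that add atoms: none
Why: Iodolactonization (5-exo, anti addition) can deliver the tethered carboxylate only to C10 on the face of the C5 side chain, giving the cis-fused γ-lactone with iodide trans at C9, and the anti-periplanar E2 elimination can use only H8 (H10 is syn to iodine), which places the alkene at C8=C9.

**Step 6**
Reactants: 10 (3aR,7aR)-3-[2-(1,3-dioxolan-2-yl)ethyl]-3a,4,5,7a-tetrahydro-1-benzofuran-2(3H)-one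
Product: 11 (3S,3aR,7aR)-3-[2-(1,3-dioxolan-2-yl)ethyl]-3-methyl-3a,4,5,7a-tetrahydro-1-benzofuran-2(3H)-one
Conditions: LiN(iPr)2, THF, −78 °C; MeI, DMPU, −78 → −30 °C
Reagents that add atoms: iodomethane, CI
Why: Lactone enolate alkylation in which both C3 epimers of 10 give one enolate and the folded cis-fused bicycle exposes only its convex face (the face of H5), so the methyl group should enter syn to H5 and set the C4 quaternary centre as needed.

**Step 7**
Reactants: 11 (3S,3aR,7aR)-3-[2-(1,3-dioxolan-2-yl)ethyl]-3-methyl-3a,4,5,7a-tetrahydro-1-benzofuran-2(3H)-one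
Product: 13 methyl (2S)-4-(1,3-dioxolan-2-yl)-2-[(1R,2R)-2-hydroxycyclohex-3-en-1-yl]-2-methylbutanoate, via potassium carboxylate 12 (not isolated)
Conditions: KOH (1.05 equiv), MeOH/H2O, 60 °C; evaporate; MeI, DMF, 0 °C → rt; neutral work-up, used at once
Reagents that add atoms: potassium hydroxide, [K+].[OH-]; iodomethane, CI
Why: Saponification opens the lactone and SN2 O-methylation of the carboxylate in DMF gives the methyl ester without the acid that would drive relactonization; no stereocentre is touched.

**Step 8**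
Reactants: 13 methyl (2S)-4-(1,3-dioxolan-2-yl)-2-[(1R,2R)-2-hydroxycyclohex-3-en-1-yl]-2-methylbutanoate
Product: 14 methyl (2S)-4-(1,3-dioxolan-2-yl)-2-methyl-2-[(1R)-2-oxocyclohex-3-en-1-yl]butanoate
Conditions: IBX, DMSO, rt
Reagents that add atoms: none
Why: IBX oxidation of the secondary allylic alcohol turns the former lactone oxygen into the C10 carbonyl needed for steps 11 and 14, and the neutral medium leaves C5 (now α to the ketone) untouched.

**Step 9**
Reactants: 14 methyl (2S)-4-(1,3-dioxolan-2-yl)-2-methyl-2-[(1R)-2-oxocyclohex-3-en-1-yl]butanoate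
Product: 15 methyl (2S)-4-(1,3-dioxolan-2-yl)-2-[(1R)-3-iodo-2-oxocyclohex-3-en-1-yl]-2-methylbutanoate
Conditions: I2, pyridine, CH2Cl2, 0 °C → rt
Reagents that add atoms: iodine, II
Why: Pyridine-promoted α-iodination of the enone (conjugate addition of pyridine, iodination of the enolate, elimination) occurs only at C9; no stereocentre is formed.

**Step 10**
Reactants: 15 methyl (2S)-4-(1,3-dioxolan-2-yl)-2-[(1R)-3-iodo-2-oxocyclohex-3-en-1-yl]-2-methylbutanoate
Product: 16 methyl (2S)-4-(1,3-dioxolan-2-yl)-2-methyl-2-[(1R)-3-methyl-2-oxocyclohex-3-en-1-yl]butanoate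
Conditions: Me4Sn, Pd2(dba)3 (2.5 mol %), AsPh3, CuI (10 mol %), NMP, 70 °C
Reagents that add atoms: tetramethylstannane, C[Sn](C)(C)C
Why: Stille coupling of the α-iodoenone under neutral conditions installs the C9 methyl group (C20) without risk to the α-stereocentre C5.

**Step 11**
Reactants: 16 methyl (2S)-4-(1,3-dioxolan-2-yl)-2-methyl-2-[(1R)-3-methyl-2-oxocyclohex-3-en-1-yl]butanoate
Product: 18 methyl (2S)-4-(1,3-dioxolan-2-yl)-2-[(1R,3R,4R)-3-(1-hydroxyethyl)-3,4-dimethyl-2-oxocyclohexyl]-2-methylbutanoate (both carbinol epimers), via lithium enolate 17 (not isolated)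
Conditions: Me2CuLi, Et2O, −78 → −30 °C; CH3CHO, −78 °C; aq NH4Cl
Reagents that add atoms: lithium dimethylcuprate, [Li+].C[Cu-]C; acetaldehyde, CC=O
Why: Cuprate conjugate addition followed by enolate aldol, in which the bulky C5 substituent sits equatorial so that axial methyl delivery to C8 should occur on the face cis to it, and the C9 enolate then adds to acetaldehyde anti to both the new C8 methyl and the C5 substituent, setting C8 and the C9 quaternary centre with C20 cis to C17.

**Step 12**
Reactants: 18 methyl (2S)-4-(1,3-dioxolan-2-yl)-2-[(1R,3R,4R)-3-(1-hydroxyethyl)-3,4-dimethyl-2-oxocyclohexyl]-2-methylbutanoate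
Product: 19 methyl (2S)-4-(1,3-dioxolan-2-yl)-2-[(1R,3S,4R)-3-ethenyl-3,4-dimethyl-2-oxocyclohexyl]-2-methylbutanoate
Conditions: methyl N-(triethylammoniosulfonyl)carbamate (Burgess reagent), PhH, 50 °C
Reagents that add atoms: none
Why: Burgess dehydration (syn-elimination through the sulfamate ester) can take a hydrogen only from the terminal methyl group because C9 is quaternary, giving the C9 vinyl group under neutral conditions that avoid retro-aldol cleavage and C5 epimerization.

**Step 13**
Reactants: 19 methyl (2S)-4-(1,3-dioxolan-2-yl)-2-[(1R,3S,4R)-3-ethenyl-3,4-dimethyl-2-oxocyclohexyl]-2-methylbutanoate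
Product: 20 methyl (2S)-2-[(1R,3S,4R)-3-ethenyl-3,4-dimethyl-2-oxocyclohexyl]-2-methyl-5-oxopentanoate
Conditions: 1 M HCl, THF, rt; used at once
Reagents that add atoms: water, O
Why: Mild acid hydrolysis of the dioxolane releases the C1 aldehyde while the ester, the β,γ-unsaturated ketone (which cannot conjugate) and C5 are unaffected.

**Step 14**
Reactants: 20 methyl (2S)-2-[(1R,3S,4R)-3-ethenyl-3,4-dimethyl-2-oxocyclohexyl]-2-methyl-5-oxopentanoate
Product: 21 methyl (1S,5S,6R,8aS)-5-ethenyl-1,5,6-trimethyl-1,2,3,5,6,7,8,8a-octahydronaphthalene-1-carboxylate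
Conditions: TiCl3(DME)1.5, Zn–Cu, DME, reflux; 20 added over 30 h by syringe pump, then reflux
Reagents that add atoms: none
Why: Low-valent titanium made from TiCl3(DME)1.5 and Zn–Cu transfers single electrons to the C1 aldehyde and the C10 ketone, the two titanium-bound ketyls (two carbons of the same, electrophilic, polarity) couple to a titanium pinacolate, and the metal then strips both oxygens at reflux to leave the C1=C10 double bond. The closest known reaction type is the intramolecular McMurry keto–aldehyde coupling to cyclohexenes. Ring A closes in the six-membered mode by joining C1 to C10 (carbonyl–carbonyl coupling, both C=O bonds exocyclic to the new ring), and because the alkene is born from the two carbonyl carbons it can only be the ring-fusion olefin, with no positional isomer possible. No stereocentre is created; C4, C5, C8 and C9 are spectators, and C5, the only enolizable position, is shielded by the adjacent quaternary C4 in a non-basic medium. The step needs intramolecular over intermolecular coupling, which slow addition at high dilution secures, and aldehyde–ketone over ketone–ester coupling, which the much lower reactivity of the hindered C18 ester secures; the isolated vinyl group is inert to the reagent.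

**Step 15**
Reactants: 22 ethyl 3-oxobutanoate
Product: 23 ethyl (2E)-3-{[(trifluoromethyl)sulfonyl]oxy}but-2-enoate
Conditions: Tf2O, aq Me4NOH, toluene, 5 °C → rt
Reagents that add atoms: trifluoromethanesulfonic anhydride, O=S(=O)(OS(=O)(=O)C(F)(F)F)C(F)(F)F
Why: O-Sulfonylation of the tetramethylammonium enolate, which lacks a chelating counter-ion and should react through the extended enolate, gives the (E)-enol triflate with the triflate trans to the ester.

**Step 16**
Reactants: 23 ethyl (2E)-3-{[(trifluoromethyl)sulfonyl]oxy}but-2-enoate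
Product: 24 (2E)-4-hydroxybut-2-en-2-yl trifluoromethanesulfonate
Conditions: iBu2AlH, CH2Cl2, −78 °C; aq potassium sodium tartrate
Reagents that add atoms: none
Why: 1,2-Reduction of the conjugated ester by iBu2AlH at low temperature gives the allylic alcohol and leaves the enol triflate and the alkene geometry intact.

**Step 17**
Reactants: 21 methyl (1S,5S,6R,8aS)-5-ethenyl-1,5,6-trimethyl-1,2,3,5,6,7,8,8a-octahydronaphthalene-1-carboxylate; 24 (2E)-4-hydroxybut-2-en-2-yl trifluoromethanesulfonate
Product: 26 methyl (1S,5S,6R,8aS)-5-[(3E)-5-hydroxy-3-methylpent-3-en-1-yl]-1,5,6-trimethyl-1,2,3,5,6,7,8,8a-octahydronaphthalene-1-carboxylate, via alkylborane 25 (not isolated)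
Conditions: 9-BBN, THF, 0 °C → rt; then 24, PdCl2(dppf)·CH2Cl2 (5 mol %), AsPh3, aq K3PO4, DMF, rt → 50 °C
Reagents that add atoms: none
Why: Hydroboration with 9-BBN is selective for the monosubstituted C9 vinyl group over the trisubstituted C1=C10 and puts boron on C12, and the B-alkyl Suzuki–Miyaura coupling with the enol triflate proceeds with retention of alkene geometry to give the 13E side chain.

**Step 18**
Reactants: 26 methyl (1S,5S,6R,8aS)-5-[(3E)-5-hydroxy-3-methylpent-3-en-1-yl]-1,5,6-trimethyl-1,2,3,5,6,7,8,8a-octahydronaphthalene-1-carboxylate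
Product: 27 methyl (1S,5S,6R,8aS)-5-[(3E)-5-(acetyloxy)-3-methylpent-3-en-1-yl]-1,5,6-trimethyl-1,2,3,5,6,7,8,8a-octahydronaphthalene-1-carboxylate (target)
Conditions: Ac2O, pyridine, DMAP (cat.), CH2Cl2, rt
Reagents that add atoms: acetic anhydride, CC(=O)OC(C)=O
Why: DMAP-catalysed acetylation of the primary allylic alcohol gives the acetate; no other group reacts.

**Compound list**

1 | dimethyl malonate | COC(=O)CC(=O)OC | starting material
2 | 2-(2-bromoethyl)-1,3-dioxolane | BrCCC1OCCO1 | starting material
3 | dimethyl 2-[2-(1,3-dioxolan-2-yl)ethyl]propanedioate | COC(=O)C(CCC1OCCO1)C(=O)OC | intermediate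
4 | cyclohex-2-en-1-ol (racemic) | OC1C=CCCC1 | starting material
5 | cyclohex-2-en-1-yl methyl carbonate (racemic) | COC(=O)OC1C=CCCC1 | intermediate
6 | dimethyl 2-[(1S)-cyclohex-2-en-1-yl]-2-[2-(1,3-dioxolan-2-yl)ethyl]propanedioate | COC(=O)C(CCC1OCCO1)(C(=O)OC)[C@@H]2C=CCCC2 | intermediate
7 | methyl 2-[(1S)-cyclohex-2-en-1-yl]-4-(1,3-dioxolan-2-yl)butanoate (both C2 epimers) | COC(=O)C(CCC1OCCO1)[C@@H]2C=CCCC2 | intermediate
8 | 2-[(1S)-cyclohex-2-en-1-yl]-4-(1,3-dioxolan-2-yl)butanoic acid (both C2 epimers) | OC(=O)C(CCC1OCCO1)[C@@H]2C=CCCC2 | intermediate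
9 | (3aR,7S,7aS)-3-[2-(1,3-dioxolan-2-yl)ethyl]-7-iodohexahydro-1-benzofuran-2(3H)-one (both C3 epimers) | O=C1O[C@@H]2[C@@H](I)CCC[C@@H]2C1CCC3OCCO3 | intermediate
10 | (3aR,7aR)-3-[2-(1,3-dioxolan-2-yl)ethyl]-3a,4,5,7a-tetrahydro-1-benzofuran-2(3H)-one (both C3 epimers) | O=C1O[C@@H]2C=CCC[C@@H]2C1CCC3OCCO3 | intermediate
11 | (3S,3aR,7aR)-3-[2-(1,3-dioxolan-2-yl)ethyl]-3-methyl-3a,4,5,7a-tetrahydro-1-benzofuran-2(3H)-one | O=C1O[C@@H]2C=CCC[C@@H]2[C@]1(C)CCC3OCCO3 | intermediate
12 | potassium (2S)-4-(1,3-dioxolan-2-yl)-2-[(1R,2R)-2-hydroxycyclohex-3-en-1-yl]-2-methylbutanoate | [K+].[O-]C(=O)[C@@](C)(CCC1OCCO1)[C@H]2CCC=C[C@H]2O | intermediate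
13 | methyl (2S)-4-(1,3-dioxolan-2-yl)-2-[(1R,2R)-2-hydroxycyclohex-3-en-1-yl]-2-methylbutanoate | COC(=O)[C@@](C)(CCC1OCCO1)[C@H]2CCC=C[C@H]2O | intermediate
14 | methyl (2S)-4-(1,3-dioxolan-2-yl)-2-methyl-2-[(1R)-2-oxocyclohex-3-en-1-yl]butanoate | COC(=O)[C@@](C)(CCC1OCCO1)[C@H]2CCC=CC2=O | intermediate
15 | methyl (2S)-4-(1,3-dioxolan-2-yl)-2-[(1R)-3-iodo-2-oxocyclohex-3-en-1-yl]-2-methylbutanoate | COC(=O)[C@@](C)(CCC1OCCO1)[C@H]2CCC=C(I)C2=O | intermediate
16 | methyl (2S)-4-(1,3-dioxolan-2-yl)-2-methyl-2-[(1R)-3-methyl-2-oxocyclohex-3-en-1-yl]butanoate | COC(=O)[C@@](C)(CCC1OCCO1)[C@H]2CCC=C(C)C2=O | intermediate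
17 | lithium (3R,6R)-6-[(2S)-4-(1,3-dioxolan-2-yl)-1-methoxy-2-methyl-1-oxobutan-2-yl]-2,3-dimethylcyclohex-1-en-1-olate | COC(=O)[C@@](C)(CCC1OCCO1)[C@H]2CC[C@@H](C)C(C)=C2[O-].[Li+] | intermediate
18 | methyl (2S)-4-(1,3-dioxolan-2-yl)-2-[(1R,3R,4R)-3-(1-hydroxyethyl)-3,4-dimethyl-2-oxocyclohexyl]-2-methylbutanoate (both carbinol epimers) | COC(=O)[C@@](C)(CCC1OCCO1)[C@H]2CC[C@@H](C)[C@](C)(C(C)O)C2=O | intermediate
19 | methyl (2S)-4-(1,3-dioxolan-2-yl)-2-[(1R,3S,4R)-3-ethenyl-3,4-dimethyl-2-oxocyclohexyl]-2-methylbutanoate | COC(=O)[C@@](C)(CCC1OCCO1)[C@H]2CC[C@@H](C)[C@](C)(C=C)C2=O | intermediate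
20 | methyl (2S)-2-[(1R,3S,4R)-3-ethenyl-3,4-dimethyl-2-oxocyclohexyl]-2-methyl-5-oxopentanoate | COC(=O)[C@@](C)(CCC=O)[C@H]1CC[C@@H](C)[C@](C)(C=C)C1=O | intermediate
21 | methyl (1S,5S,6R,8aS)-5-ethenyl-1,5,6-trimethyl-1,2,3,5,6,7,8,8a-octahydronaphthalene-1-carboxylate | COC(=O)[C@@]1(C)CCC=C2[C@@H]1CC[C@@H](C)[C@]2(C)C=C | intermediate
22 | ethyl 3-oxobutanoate (ethyl acetoacetate) | CCOC(=O)CC(C)=O | starting material
23 | ethyl (2E)-3-{[(trifluoromethyl)sulfonyl]oxy}but-2-enoate | CCOC(=O)/C=C(\C)OS(=O)(=O)C(F)(F)F | intermediate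
24 | (2E)-4-hydroxybut-2-en-2-yl trifluoromethanesulfonate | OC/C=C(\C)OS(=O)(=O)C(F)(F)F | intermediate
25 | methyl (1S,5S,6R,8aS)-5-[2-(9-borabicyclo[3.3.1]nonan-9-yl)ethyl]-1,5,6-trimethyl-1,2,3,5,6,7,8,8a-octahydronaphthalene-1-carboxylate | COC(=O)[C@@]1(C)CCC=C2[C@@H]1CC[C@@H](C)[C@]2(C)CCB3C4CCCC3CCC4 | intermediate
26 | methyl (1S,5S,6R,8aS)-5-[(3E)-5-hydroxy-3-methylpent-3-en-1-yl]-1,5,6-trimethyl-1,2,3,5,6,7,8,8a-octahydronaphthalene-1-carboxylate | COC(=O)[C@@]1(C)CCC=C2[C@@H]1CC[C@@H](C)[C@]2(C)CC/C(C)=C/CO | intermediate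
27 | methyl (1S,5S,6R,8aS)-5-[(3E)-5-(acetyloxy)-3-methylpent-3-en-1-yl]-1,5,6-trimethyl-1,2,3,5,6,7,8,8a-octahydronaphthalene-1-carboxylate | COC(=O)[C@@]1(C)CCC=C2[C@@H]1CC[C@@H](C)[C@]2(C)CC/C(C)=C/COC(C)=O | target

**Step count**

Total: 18 steps. Longest linear sequence: 15 steps (steps 2–14, 17, 18).

**Steps most likely to fail**

Step 14 (key step). The hindered titanium pinacolate may resist deoxygenation, intermolecular coupling may compete, or the Lewis-acidic titanium may epimerize C5. The fallback sets out from 20 and comes back at 21, closing the ring in two stages with known chemistry. SmI2 in THF/t-BuOH at −78 °C should give, by intramolecular pinacol coupling, the cis-4,4a-diol F1. 1,1′-Thiocarbonyldiimidazole with DMAP in hot toluene should convert it into the cyclic thionocarbonate F2. Heating F2 in P(OMe)3 (Corey–Winter olefination) should extrude CO2 and sulfur stereospecifically and give 21.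

Step 11. The substrate-controlled methyl delivery may show poor facial selectivity, or proton transfer and retro-aldol cleavage may interfere with the enolate trapping. The fallback sets out from 16 and comes back at 18, replacing substrate control by catalyst control. Me3Al with CuTC (C5H3CuO2S) and a BINOL-derived phosphoramidite ligand, chosen so that its sense reinforces the cis face, in Et2O at −30 °C, followed by TMSOTf, should give the isolable silyl enol ether F3. MeLi in THF then regenerates the copper-free lithium enolate 17, and ZnCl2 followed by CH3CHO should give 18.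

Step 7. The γ-hydroxy ester may relactonize during work-up or chromatography. The fallback sets out from 11 and comes back at 14, bypassing 13 and step 8. After saponification to 12, the allylic alcohol is oxidized in the basic aqueous solution (TEMPO cat., NaOCl, KBr, pH 9, 0 °C) while the carboxylate is still ionized. Acidification should then give the enone acid F4, which can no longer lactonize, and TMSCHN2 in MeOH/toluene should give 14.

**Further compounds**

F1 | step 14 | methyl (1S,5S,6R,8aR)-5-ethenyl-4,4a-dihydroxy-1,5,6-trimethyldecahydronaphthalene-1-carboxylate (cis-4,4a-diol, configuration at C4/C4a left open) | COC(=O)[C@@]1(C)CCC(O)C2(O)[C@@H]1CC[C@@H](C)[C@]2(C)C=C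
F2 | step 14 | cyclic 4,4a-thionocarbonate of F1 (1,3-dioxolane-2-thione fused at C4/C4a) | COC(=O)[C@@]1(C)CCC2OC(=S)OC23[C@@H]1CC[C@@H](C)[C@]3(C)C=C
F3 | step 11 | methyl (2S)-2-{(1R,4R)-3,4-dimethyl-2-[(trimethylsilyl)oxy]cyclohex-2-en-1-yl}-4-(1,3-dioxolan-2-yl)-2-methylbutanoate | COC(=O)[C@@](C)(CCC1OCCO1)[C@H]2CC[C@@H](C)C(C)=C2O[Si](C)(C)C
F4 | step 7 | (2S)-4-(1,3-dioxolan-2-yl)-2-methyl-2-[(1R)-2-oxocyclohex-3-en-1-yl]butanoic acid | OC(=O)[C@@](C)(CCC1OCCO1)[C@H]2CCC=CC2=O
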